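**Retrosynthetic overview**
Numbering: cyclohexane C5–C10; C10 carries the methyl and the vinyl C1=C2; C5 carries C4(=C3H2)C15H2OH; lactone O–C6, C7–C11(=C13H2)–C12(=O); C8 carries the ester.
The strategy rests on the α-methylene-γ-butyrolactone trans-fused to the cyclohexane through C6 and C7, in a ring whose substituents are all equatorial except the C10 methyl.
Last bonds: acylation of O8 with the silyl-protected (E)-2-(hydroxymethyl)but-2-enoic acid, then removal of the silyl groups.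
Key disconnection: C6–C7 and O6–C12 together, by a chromium Barbier (Nozaki–Hiyama–Kishi) cyclisation of an open-chain (E)-2-(bromomethyl)enoate aldehyde; the cyclohexane closes first, the lactone second, and no ring exists before this step.
Precursor: C5–C10 by an enantioselective boron-enolate Ireland–Claisen rearrangement of an (E)-allylic but-3-enoate (C8 from (R)-glycidol); the C7=C11 unit by alkyne trans-hydrostannation, carbonylation and bromination.

Key step: step 21

Abbreviations: TBS = tert-butyldimethylsilyl, TBDPS = tert-butyldiphenylsilyl, TES = triethylsilyl, PMB = 4-methoxybenzyl; locants C1–C15 are those of the overview.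
Assumption: the (R,R)-diazaborolidine is taken to give the (5R,10S) series in step 9; the chair model fixes only the relative configuration, so if the sense proves opposite the (S,S)-reagent is used with nothing else changed.

**Route**

Step 1
Reactants: 1 (R)-glycidol
Product: 3 (S)-2-{[(4-methoxybenzyl)oxy]methyl}oxirane, via sodium alkoxide 2 (not isolated)
Conditions: NaH, DMF, 0 °C; then PMBCl, n-Bu4NI (cat.), 0 °C to rt
Reagents that add atoms: 4-methoxybenzyl chloride, COc1ccc(CCl)cc1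
Why: Williamson etherification of the alkoxide, which does not touch the stereocentre (the change from R to S is only a change of CIP priorities).

Step 2
Reactants: 3 (S)-2-{[(4-methoxybenzyl)oxy]methyl}oxirane
Product: 4 (S)-1-[(4-methoxybenzyl)oxy]pent-4-yn-2-ol
Conditions: LiC≡CH·H2NCH2CH2NH2, DMSO, 0 °C to rt; H2O
Reagents that add atoms: lithium acetylide (ethylenediamine complex), [Li]C#C
Why: SN2 opening of the epoxide at its unsubstituted carbon by the acetylide forms C9–C10 and leaves the C8 stereocentre as it is.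

Step 3
Reactants: 4 (S)-1-[(4-methoxybenzyl)oxy]pent-4-yn-2-ol
Product: 5 (S)-tert-butyl({1-[(4-methoxybenzyl)oxy]pent-4-yn-2-yl}oxy)dimethylsilane
Conditions: TBSCl, imidazole, DMF, rt
Reagents that add atoms: tert-butyldimethylsilyl chloride, CC(C)(C)[Si](C)(C)Cl
Why: Standard silylation of the secondary alcohol; this ether keeps O8 out of the later lactonisation.

Step 4
Reactants: 5 (S)-tert-butyl({1-[(4-methoxybenzyl)oxy]pent-4-yn-2-yl}oxy)dimethylsilane
Product: 8 (2E,5S)-5-(TBSO)-6-(PMBO)-3-methylhex-2-en-1-ol, via alkenylalane 6 (not isolated), via lithium alanate 7 (not isolated)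
Conditions: Me3Al, Cp2ZrCl2, CH2Cl2, 0 °C to rt; then n-BuLi, THF, −78 °C; (CH2O)n, −78 °C to rt; aq. potassium sodium tartrate
Reagents that add atoms: trimethylaluminium, C[Al](C)C; formaldehyde (as paraformaldehyde), C=O
Why: Negishi zirconium-catalysed carboalumination adds methyl and aluminium syn with aluminium on the terminal carbon, and the alanate adds to formaldehyde with retention, so the (E)-trisubstituted allylic alcohol (C9 trans to C2) should result.

Step 5
Reactants: 9 2-methylenepropane-1,3-diol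
Product: 10 2-{[(tert-butyldiphenylsilyl)oxy]methyl}prop-2-en-1-ol
Conditions: 9 (excess), TBDPSCl, imidazole, THF, 0 °C
Reagents that add atoms: tert-butyl(chloro)diphenylsilane, CC(C)(C)[Si](Cl)(c1ccccc1)c1ccccc1
Why: Statistical monosilylation of a symmetrical diol used in excess; the bulky silyl chloride disfavours the second silylation.

Step 6
Reactants: 10 2-{[(tert-butyldiphenylsilyl)oxy]methyl}prop-2-en-1-ol
Product: 11 tert-butyl{[2-(chloromethyl)prop-2-en-1-yl]oxy}diphenylsilane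
Conditions: MsCl, 2,4,6-collidine, LiCl, DMF, 0 °C
Reagents that add atoms: lithium chloride, [Li+].[Cl-]
Why: Mesylation and in situ chloride displacement at a primary allylic carbon under non-acidic conditions that spare the silyl ether.

Step 7
Reactants: 11 tert-butyl{[2-(chloromethyl)prop-2-en-1-yl]oxy}diphenylsilane
Product: 13 3-{[(tert-butyldiphenylsilyl)oxy]methyl}but-3-enoic acid, via allylmagnesium chloride 12 (not isolated)
Conditions: Mg, THF, 0 °C (slow addition); CO2, −78 °C; cold aq. HCl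
Reagents that add atoms: carbon dioxide, O=C=O
Why: Carboxylation of an allylic Grignard reagent; its two CH2 termini are not equivalent, and the six-membered SE2′ path with CO2 should deliver the wanted but-3-enoic acid, which is kept cold and free of base to stay out of conjugation.

Step 8
Reactants: 8 (2E,5S)-5-(TBSO)-6-(PMBO)-3-methylhex-2-en-1-ol; 13 3-{[(tert-butyldiphenylsilyl)oxy]methyl}but-3-enoic acid
Product: 14 (2E,5S)-5-(TBSO)-6-(PMBO)-3-methylhex-2-en-1-yl 3-[(TBDPSO)methyl]but-3-enoate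
Conditions: DCC, DMAP (cat.), CH2Cl2, 0 °C
Reagents that add atoms: none
Why: Steglich esterification, run cold with little DMAP so that the β,γ-double bond of the acid does not move into conjugation.

Step 9
Reactants: 14 (2E,5S)-5-(TBSO)-6-(PMBO)-3-methylhex-2-en-1-yl 3-[(TBDPSO)methyl]but-3-enoate
Product: 16 (2R,3S,5S)-3-ethenyl-3-methyl-5-(TBSO)-6-(PMBO)-2-[3-(TBDPSO)prop-1-en-2-yl]hexanoic acid, via boron dienolate 15 (not isolated)
Conditions: (R,R)-PhCH(NHSO2Ar)CH(NHSO2Ar)Ph (Ar = 3,5-(CF3)2C6H3), BBr3, CH2Cl2, rt, then evaporation; 14, Et3N, toluene–hexane, −78 °C, then 4 °C; aq. work-up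
Reagents that add atoms: none
Why: Enantioselective boron-enolate Ireland–Claisen rearrangement: Et3N in the non-polar medium is expected to give the E(O) dienolate (C4 cis to the allylic oxygen), the (E)-allyl unit places C9 equatorial and the methyl axial in the chair so that C5 and C10 form with the anti relation of the target, and the C2-symmetric diazaborolidine selects the enolate face and thereby the absolute configuration (5R,10S).

Step 10
Reactants: 16 (2R,3S,5S)-3-ethenyl-3-methyl-5-(TBSO)-6-(PMBO)-2-[3-(TBDPSO)prop-1-en-2-yl]hexanoic acid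
Product: 17 (2R,3S,5S)-3-ethenyl-3-methyl-5-(TBSO)-6-(PMBO)-2-[3-(TBDPSO)prop-1-en-2-yl]hexan-1-ol
Conditions: LiAlH4, THF, 0 °C to rt; H2O, aq. NaOH
Reagents that add atoms: none
Why: Hydride reduction of the carboxylic acid to the primary alcohol (C6); silyl ethers, the PMB ether and the isolated alkenes are inert.

Step 11
Reactants: 17 (2R,3S,5S)-3-ethenyl-3-methyl-5-(TBSO)-6-(PMBO)-2-[3-(TBDPSO)prop-1-en-2-yl]hexan-1-ol
Product: 18 triethylsilyl ether of 17 at O6
Conditions: TESCl, imidazole, CH2Cl2, 0 °C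
Reagents that add atoms: chlorotriethylsilane, CC[Si](Cl)(CC)CC
Why: Silylation of the primary alcohol with a group that can later be removed beside the secondary TBS and the primary TBDPS ethers.

Step 12
Reactants: 18 triethylsilyl ether of 17
Product: 19 (2S,4S,5R)-2-(TBSO)-4-ethenyl-4-methyl-5-[(TESO)methyl]-6-[(TBDPSO)methyl]hept-6-en-1-ol
Conditions: DDQ, CH2Cl2–aq. pH 7 buffer, 0 °C
Reagents that add atoms: none
Why: Oxidative cleavage of the PMB ether (hydride abstraction, hydrolysis of the oxocarbenium ion) frees O7 and leaves silyl ethers and alkenes untouched.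

Step 13
Reactants: 19 (2S,4S,5R)-2-(TBSO)-4-ethenyl-4-methyl-5-[(TESO)methyl]-6-[(TBDPSO)methyl]hept-6-en-1-ol
Product: 20 (2S,4S,5R)-2-(TBSO)-4-ethenyl-4-methyl-5-[(TESO)methyl]-6-[(TBDPSO)methyl]hept-6-enal
Conditions: Dess–Martin periodinane, NaHCO3, CH2Cl2, 0 °C to rt
Reagents that add atoms: none
Why: Dess–Martin oxidation is mild and non-basic, so the α-silyloxy aldehyde should keep its C8 configuration.

Step 14
Reactants: 20 (2S,4S,5R)-2-(TBSO)-4-ethenyl-4-methyl-5-[(TESO)methyl]-6-[(TBDPSO)methyl]hept-6-enal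
Product: 21 (3R,4S,6S)-6-(TBSO)-4-ethenyl-4-methyl-3-[(TESO)methyl]-2-[(TBDPSO)methyl]oct-1-en-7-yne
Conditions: dimethyl (1-diazo-2-oxopropyl)phosphonate, K2CO3, MeOH, 0 °C to rt
Reagents that add atoms: dimethyl (1-diazo-2-oxopropyl)phosphonate, COP(=O)(OC)C(=[N+]=[N-])C(C)=O
Why: Ohira–Bestmann (Seyferth–Gilbert) homologation turns the aldehyde into the terminal alkyne C7≡C11 under mild carbonate conditions.

Step 15
Reactants: 21 (3R,4S,6S)-6-(TBSO)-4-ethenyl-4-methyl-3-[(TESO)methyl]-2-[(TBDPSO)methyl]oct-1-en-7-yne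
Product: 23 (4S,6S,7R)-4-(TBSO)-6-ethenyl-6-methyl-7-[(TESO)methyl]-8-[(TBDPSO)methyl]non-8-en-2-yn-1-ol, via lithium acetylide 22 (not isolated)
Conditions: n-BuLi, THF, −78 °C; (CH2O)n, −78 °C to rt; H2O
Reagents that add atoms: formaldehyde (as paraformaldehyde), C=O
Why: Addition of the lithium acetylide to formaldehyde installs C13 as the free propargylic alcohol that directs the next step.

Step 16
Reactants: 23 (4S,6S,7R)-4-(TBSO)-6-ethenyl-6-methyl-7-[(TESO)methyl]-8-[(TBDPSO)methyl]non-8-en-2-yn-1-ol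
Product: 25 (2Z,4S,6S,7R)-2-iodo-4-(TBSO)-6-ethenyl-6-methyl-7-[(TESO)methyl]-8-[(TBDPSO)methyl]nona-2,8-dien-1-ol, via alkenylstannane 24 (not isolated)
Conditions: Bu3SnH, [Cp*RuCl]4 (cat., Cp* = C5Me5), CH2Cl2, rt; then I2, −78 to 0 °C
Reagents that add atoms: iodine, II
Why: Hydroxyl-directed ruthenium-catalysed trans-hydrostannation (hydrogen bond from the OH to the Ru–Cl unit) puts tin on C11 and hydrogen on C7 on opposite faces, and iododestannylation with retention fixes the olefin geometry with iodine cis to C8.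

Step 17
Reactants: 25 (2Z,4S,6S,7R)-2-iodo-4-(TBSO)-6-ethenyl-6-methyl-7-[(TESO)methyl]-8-[(TBDPSO)methyl]nona-2,8-dien-1-ol
Product: 26 methyl (2Z,4S,6S,7R)-2-(hydroxymethyl)-4-(TBSO)-6-ethenyl-6-methyl-7-[(TESO)methyl]-8-[(TBDPSO)methyl]nona-2,8-dienoate
Conditions: PdCl2(PPh3)2 (cat.), CO (1 atm), Et3N, MeOH–THF, 50 °C
Reagents that add atoms: carbon monoxide, [C-]#[O+]; methanol, CO
Why: Palladium-catalysed methoxycarbonylation of the alkenyl iodide (oxidative addition, CO insertion, methanolysis) proceeds with retention, so the ester C12 ends cis to C8.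

Step 18
Reactants: 26 methyl (2Z,4S,6S,7R)-2-(hydroxymethyl)-4-(TBSO)-6-ethenyl-6-methyl-7-[(TESO)methyl]-8-[(TBDPSO)methyl]nona-2,8-dienoate
Product: 27 methyl (2E,4S,6S,7R)-2-(bromomethyl)-4-(TBSO)-6-ethenyl-6-methyl-7-[(TESO)methyl]-8-[(TBDPSO)methyl]nona-2,8-dienoate
Conditions: CBr4, PPh3, CH2Cl2, −20 to 0 °C
Reagents that add atoms: carbon tetrabromide, BrC(Br)(Br)Br
Why: Appel bromination is an SN2 displacement at the primary allylic carbon C13, so the olefin geometry (C8 trans to CH2Br) should be kept if the reaction is short and cold.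

Step 19
Reactants: 27 methyl (2E,4S,6S,7R)-2-(bromomethyl)-4-(TBSO)-6-ethenyl-6-methyl-7-[(TESO)methyl]-8-[(TBDPSO)methyl]nona-2,8-dienoate
Product: 28 methyl (2E,4S,6S,7R)-2-(bromomethyl)-4-(TBSO)-6-ethenyl-7-(hydroxymethyl)-6-methyl-8-[(TBDPSO)methyl]nona-2,8-dienoate
Conditions: HF·pyridine, pyridine, THF, 0 °C
Reagents that add atoms: none
Why: Buffered HF·pyridine cleaves the primary TES ether much faster than the secondary TBS or the primary TBDPS ether and does not attack the allylic bromide.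

Step 20
Reactants: 28 methyl (2E,4S,6S,7R)-2-(bromomethyl)-4-(TBSO)-6-ethenyl-7-(hydroxymethyl)-6-methyl-8-[(TBDPSO)methyl]nona-2,8-dienoate
Product: 29 methyl (2E,4S,6S,7R)-2-(bromomethyl)-4-(TBSO)-6-ethenyl-7-formyl-6-methyl-8-[(TBDPSO)methyl]nona-2,8-dienoate
Conditions: Dess–Martin periodinane, NaHCO3, CH2Cl2, 0 °C; used at once
Reagents that add atoms: none
Why: Dess–Martin oxidation gives the C6 aldehyde under near-neutral conditions, which should avoid epimerisation at C5 and migration of the C4=C3 bond into conjugation.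

Step 21
Reactants: 29 methyl (2E,4S,6S,7R)-2-(bromomethyl)-4-(TBSO)-6-ethenyl-7-formyl-6-methyl-8-[(TBDPSO)methyl]nona-2,8-dienoate
Product: 32 8α-(TBSO)-15-(TBDPSO)-elema-1,3,11(13)-trien-12,6α-olide (5αH,6βH,7αH,8βH,10β-methyl), via allylchromium 30 (not isolated), via hydroxy ester 31 (not isolated)
Conditions: CrCl2 (excess), THF, high dilution, 0 °C to rt; aq. NH4Cl; then PPTS (cat.), toluene, 40 °C
Reagents that add atoms: none
Why: Two equivalents of CrCl2 reduce the allylic C13–Br bond to the 2-(methoxycarbonyl)allylchromium species 30, whose γ-carbon C7 adds to the C6 aldehyde through a closed six-membered Zimmerman–Traxler chair with allylic transposition, so that the C11=C13 methylene appears as the C6–C7 bond forms; the closest known reaction type is the intramolecular Nozaki–Hiyama–Kishi (chromium Barbier) allylation of aldehydes by 2-(bromomethyl)acrylates that gives ring-fused α-methylene-γ-butyrolactones. The cyclohexane closes by 6-exo-trig addition to the aldehyde, and the lactone by 5-exo-trig acyl substitution of the C6 oxygen (chromium alkoxide, or the alcohol 31 under PPTS) at the ester carbon C12 with loss of methanol. C7 is controlled by the olefin geometry: with C8 trans to CH2Cr, C8 sits equatorial in the metal-containing chair and the new C6–O and C7–C11 bonds come out anti, that is trans-diequatorial on the ring. C6 is controlled by the carbocyclic chair, in which the C5 side chain, the C8 silyloxy group and the C10 vinyl group are equatorial and only the C10 methyl is axial; this fixes the aldehyde face and gives H6 β and H7 α. The step needs addition that is faster than E/Z equilibration of the allylchromium, which is served by the easy six-ring closure at 0 °C under high dilution, and lactonisation at O6 only, which is secured because O8 is a silyl ether.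

Step 22
Reactants: 32 8α-(TBSO)-15-(TBDPSO)-elema-1,3,11(13)-trien-12,6α-olide
Product: 33 8α-hydroxy-15-(TBDPSO)-elema-1,3,11(13)-trien-12,6α-olide
Conditions: aq. HF (48%), MeCN, 0 °C
Reagents that add atoms: none
Why: Acidic fluoride cleaves the secondary TBS ether far faster than the primary TBDPS ether, and the non-basic medium should not open or transpose the lactone.

Step 23
Reactants: 34 but-2-yn-1-ol
Product: 36 (E)-2-iodobut-2-en-1-ol, via alkenylstannane 35 (not isolated)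
Conditions: Bu3SnH, PdCl2(PPh3)2 (cat.), THF, 0 °C to rt; then I2, CH2Cl2, 0 °C
Reagents that add atoms: iodine, II
Why: Palladium-catalysed syn-hydrostannation places tin mainly on the carbon next to the CH2OH group, and iododestannylation with retention gives the iodide with the methyl cis to CH2OH; the minor 3-iodo isomer is removed by chromatography.

Step 24
Reactants: 36 (E)-2-iodobut-2-en-1-ol
Product: 37 (E)-tert-butyl[(2-iodobut-2-en-1-yl)oxy]dimethylsilane
Conditions: TBSCl, imidazole, CH2Cl2, rt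
Reagents that add atoms: tert-butyldimethylsilyl chloride, CC(C)(C)[Si](C)(C)Cl
Why: Standard silylation of the primary allylic alcohol.

Step 25
Reactants: 37 (E)-tert-butyl[(2-iodobut-2-en-1-yl)oxy]dimethylsilane
Product: 39 (E)-2-[(TBSO)methyl]but-2-enoic acid, via alkenyllithium 38 (not isolated)
Conditions: t-BuLi (2 equiv), Et2O, −78 °C; CO2, −78 °C; cold aq. HCl (pH 3)
Reagents that add atoms: carbon dioxide, O=C=O
Why: Iodine–lithium exchange gives a configurationally stable alkenyllithium (kept at −78 °C to prevent silyl migration from oxygen to carbon), and carboxylation with retention gives the acid with the methyl trans to the carboxyl group.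

Step 26
Reactants: 33 8α-hydroxy-15-(TBDPSO)-elema-1,3,11(13)-trien-12,6α-olide; 39 (E)-2-[(TBSO)methyl]but-2-enoic acid
Product: 41 8α-{(E)-2-[(TBSO)methyl]but-2-enoyloxy}-15-(TBDPSO)-elema-1,3,11(13)-trien-12,6α-olide, via mixed anhydride 40 (not isolated)
Conditions: 39, 2,4,6-trichlorobenzoyl chloride, Et3N, THF, rt; then 33, DMAP, toluene, rt
Reagents that add atoms: none
Why: Yamaguchi esterification acylates the only free hydroxyl (O8); the acid has the thermodynamically preferred tiglate-type geometry, so DMAP should not isomerise it.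

Step 27
Reactants: 41 8α-{(E)-2-[(TBSO)methyl]but-2-enoyloxy}-15-(TBDPSO)-elema-1,3,11(13)-trien-12,6α-olide
Product: 42 CNP0111202.2, 8α-[(E)-2-(hydroxymethyl)but-2-enoyloxy]-15-hydroxyelema-1,3,11(13)-trien-12,6α-olide
Conditions: HF·pyridine, THF, 0 °C to rt
Reagents that add atoms: none
Why: Acidic fluoride removes the TBS and TBDPS ethers without base, so the two esters and the two Michael acceptors should survive.

**Compound list**
1 | (R)-glycidol | OC[C@@H]1CO1 | starting material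
2 | sodium (R)-oxiran-2-ylmethanolate | [Na+].[O-]C[C@@H]1CO1 | intermediate
3 | (S)-2-{[(4-methoxybenzyl)oxy]methyl}oxirane | COc1ccc(COC[C@@H]2CO2)cc1 | intermediate
4 | (S)-1-[(4-methoxybenzyl)oxy]pent-4-yn-2-ol | COc1ccc(COC[C@@H](O)CC#C)cc1 | intermediate
5 | (S)-tert-butyl({1-[(4-methoxybenzyl)oxy]pent-4-yn-2-yl}oxy)dimethylsilane | COc1ccc(COC[C@@H](O[Si](C)(C)C(C)(C)C)CC#C)cc1 | intermediate
6 | dimethyl[(1E,4S)-4-(TBSO)-5-(PMBO)-2-methylpent-1-en-1-yl]alane | COc1ccc(COC[C@@H](O[Si](C)(C)C(C)(C)C)C/C(C)=C/[Al](C)C)cc1 | intermediate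
7 | lithium butyl(dimethyl)alanate of 6 | [Li+].COc1ccc(COC[C@@H](O[Si](C)(C)C(C)(C)C)C/C(C)=C/[Al-](C)(C)CCCC)cc1 | intermediate
8 | (2E,5S)-5-(TBSO)-6-(PMBO)-3-methylhex-2-en-1-ol | COc1ccc(COC[C@@H](O[Si](C)(C)C(C)(C)C)C/C(C)=C/CO)cc1 | intermediate
9 | 2-methylenepropane-1,3-diol | C=C(CO)CO | starting material
10 | 2-{[(tert-butyldiphenylsilyl)oxy]methyl}prop-2-en-1-ol | C=C(CO)CO[Si](c1ccccc1)(c1ccccc1)C(C)(C)C | intermediate
11 | tert-butyl{[2-(chloromethyl)prop-2-en-1-yl]oxy}diphenylsilane | C=C(CCl)CO[Si](c1ccccc1)(c1ccccc1)C(C)(C)C | intermediate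
12 | {2-[(TBDPSO)methyl]prop-2-en-1-yl}magnesium chloride | C=C(C[Mg]Cl)CO[Si](c1ccccc1)(c1ccccc1)C(C)(C)C | intermediate
13 | 3-{[(tert-butyldiphenylsilyl)oxy]methyl}but-3-enoic acid | C=C(CC(=O)O)CO[Si](c1ccccc1)(c1ccccc1)C(C)(C)C | intermediate
14 | (2E,5S)-5-(TBSO)-6-(PMBO)-3-methylhex-2-en-1-yl 3-[(TBDPSO)methyl]but-3-enoate | COc1ccc(COC[C@@H](O[Si](C)(C)C(C)(C)C)C/C(C)=C/COC(=O)CC(=C)CO[Si](c2ccccc2)(c2ccccc2)C(C)(C)C)cc1 | intermediate
15 | E(O) boron dienolate of 14 on the (4R,5R)-diazaborolidine (C4 cis to the allylic oxygen) | C=C(CO[Si](c1ccccc1)(c1ccccc1)C(C)(C)C)/C=C(\OC/C=C(\C)C[C@H](O[Si](C)(C)C(C)(C)C)COCc1ccc(OC)cc1)OB1N(S(=O)(=O)c2cc(cc(c2)C(F)(F)F)C(F)(F)F)[C@H](c2ccccc2)[C@@H](c2ccccc2)N1S(=O)(=O)c1cc(cc(c1)C(F)(F)F)C(F)(F)F | intermediate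
16 | (2R,3S,5S)-3-ethenyl-3-methyl-5-(TBSO)-6-(PMBO)-2-[3-(TBDPSO)prop-1-en-2-yl]hexanoic acid | C=C[C@](C)(C[C@H](O[Si](C)(C)C(C)(C)C)COCc1ccc(OC)cc1)[C@@H](C(=O)O)C(=C)CO[Si](c1ccccc1)(c1ccccc1)C(C)(C)C | intermediate
17 | (2R,3S,5S)-3-ethenyl-3-methyl-5-(TBSO)-6-(PMBO)-2-[3-(TBDPSO)prop-1-en-2-yl]hexan-1-ol | C=C[C@](C)(C[C@H](O[Si](C)(C)C(C)(C)C)COCc1ccc(OC)cc1)[C@@H](CO)C(=C)CO[Si](c1ccccc1)(c1ccccc1)C(C)(C)C | intermediate
18 | triethylsilyl ether of 17 at O6 | C=C[C@](C)(C[C@H](O[Si](C)(C)C(C)(C)C)COCc1ccc(OC)cc1)[C@@H](CO[Si](CC)(CC)CC)C(=C)CO[Si](c1ccccc1)(c1ccccc1)C(C)(C)C | intermediate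
19 | (2S,4S,5R)-2-(TBSO)-4-ethenyl-4-methyl-5-[(TESO)methyl]-6-[(TBDPSO)methyl]hept-6-en-1-ol | C=C[C@](C)(C[C@H](O[Si](C)(C)C(C)(C)C)CO)[C@@H](CO[Si](CC)(CC)CC)C(=C)CO[Si](c1ccccc1)(c1ccccc1)C(C)(C)C | intermediate
20 | (2S,4S,5R)-2-(TBSO)-4-ethenyl-4-methyl-5-[(TESO)methyl]-6-[(TBDPSO)methyl]hept-6-enal | C=C[C@](C)(C[C@H](O[Si](C)(C)C(C)(C)C)C=O)[C@@H](CO[Si](CC)(CC)CC)C(=C)CO[Si](c1ccccc1)(c1ccccc1)C(C)(C)C | intermediate
21 | (3R,4S,6S)-6-(TBSO)-4-ethenyl-4-methyl-3-[(TESO)methyl]-2-[(TBDPSO)methyl]oct-1-en-7-yne | C=C[C@](C)(C[C@H](O[Si](C)(C)C(C)(C)C)C#C)[C@@H](CO[Si](CC)(CC)CC)C(=C)CO[Si](c1ccccc1)(c1ccccc1)C(C)(C)C | intermediate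
22 | lithium acetylide of 21 | C=C[C@](C)(C[C@H](O[Si](C)(C)C(C)(C)C)C#C[Li])[C@@H](CO[Si](CC)(CC)CC)C(=C)CO[Si](c1ccccc1)(c1ccccc1)C(C)(C)C | intermediate
23 | (4S,6S,7R)-4-(TBSO)-6-ethenyl-6-methyl-7-[(TESO)methyl]-8-[(TBDPSO)methyl]non-8-en-2-yn-1-ol | C=C[C@](C)(C[C@H](O[Si](C)(C)C(C)(C)C)C#CCO)[C@@H](CO[Si](CC)(CC)CC)C(=C)CO[Si](c1ccccc1)(c1ccccc1)C(C)(C)C | intermediate
24 | (2Z)-2-(tributylstannyl) analogue of 25 (tin on C11, cis to C8) | C=C[C@](C)(C[C@H](O[Si](C)(C)C(C)(C)C)/C=C(/CO)[Sn](CCCC)(CCCC)CCCC)[C@@H](CO[Si](CC)(CC)CC)C(=C)CO[Si](c1ccccc1)(c1ccccc1)C(C)(C)C | intermediate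
25 | (2Z,4S,6S,7R)-2-iodo-4-(TBSO)-6-ethenyl-6-methyl-7-[(TESO)methyl]-8-[(TBDPSO)methyl]nona-2,8-dien-1-ol | C=C[C@](C)(C[C@H](O[Si](C)(C)C(C)(C)C)/C=C(/CO)I)[C@@H](CO[Si](CC)(CC)CC)C(=C)CO[Si](c1ccccc1)(c1ccccc1)C(C)(C)C | intermediate
26 | methyl (2Z,4S,6S,7R)-2-(hydroxymethyl)-4-(TBSO)-6-ethenyl-6-methyl-7-[(TESO)methyl]-8-[(TBDPSO)methyl]nona-2,8-dienoate | C=C[C@](C)(C[C@H](O[Si](C)(C)C(C)(C)C)/C=C(/CO)C(=O)OC)[C@@H](CO[Si](CC)(CC)CC)C(=C)CO[Si](c1ccccc1)(c1ccccc1)C(C)(C)C | intermediate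
27 | methyl (2E,4S,6S,7R)-2-(bromomethyl)-4-(TBSO)-6-ethenyl-6-methyl-7-[(TESO)methyl]-8-[(TBDPSO)methyl]nona-2,8-dienoate | C=C[C@](C)(C[C@H](O[Si](C)(C)C(C)(C)C)/C=C(/CBr)C(=O)OC)[C@@H](CO[Si](CC)(CC)CC)C(=C)CO[Si](c1ccccc1)(c1ccccc1)C(C)(C)C | intermediate
28 | methyl (2E,4S,6S,7R)-2-(bromomethyl)-4-(TBSO)-6-ethenyl-7-(hydroxymethyl)-6-methyl-8-[(TBDPSO)methyl]nona-2,8-dienoate | C=C[C@](C)(C[C@H](O[Si](C)(C)C(C)(C)C)/C=C(/CBr)C(=O)OC)[C@@H](CO)C(=C)CO[Si](c1ccccc1)(c1ccccc1)C(C)(C)C | intermediate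
29 | methyl (2E,4S,6S,7R)-2-(bromomethyl)-4-(TBSO)-6-ethenyl-7-formyl-6-methyl-8-[(TBDPSO)methyl]nona-2,8-dienoate (key-step precursor) | C=C[C@](C)(C[C@H](O[Si](C)(C)C(C)(C)C)/C=C(/CBr)C(=O)OC)[C@@H](C=O)C(=C)CO[Si](c1ccccc1)(c1ccccc1)C(C)(C)C | intermediate
30 | allylchromium dichloride from 29 (CrCl2 on C13) | C=C[C@](C)(C[C@H](O[Si](C)(C)C(C)(C)C)/C=C(/C[Cr](Cl)Cl)C(=O)OC)[C@@H](C=O)C(=C)CO[Si](c1ccccc1)(c1ccccc1)C(C)(C)C | intermediate
31 | cyclised hydroxy ester: methyl 2-[cyclohexyl]acrylate with 6α-OH, 8α-OTBS, 5β side chain, 10α-vinyl, 10β-methyl | C=C[C@]1(C)C[C@H](O[Si](C)(C)C(C)(C)C)[C@@H](C(=C)C(=O)OC)[C@H](O)[C@H]1C(=C)CO[Si](c1ccccc1)(c1ccccc1)C(C)(C)C | intermediate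
32 | 8α-(TBSO)-15-(TBDPSO)-elema-1,3,11(13)-trien-12,6α-olide (key-step product) | C=C[C@]1(C)C[C@H](O[Si](C)(C)C(C)(C)C)[C@H]2C(=C)C(=O)O[C@@H]2[C@H]1C(=C)CO[Si](c1ccccc1)(c1ccccc1)C(C)(C)C | intermediate
33 | 8α-hydroxy-15-(TBDPSO)-elema-1,3,11(13)-trien-12,6α-olide | C=C[C@]1(C)C[C@H](O)[C@H]2C(=C)C(=O)O[C@@H]2[C@H]1C(=C)CO[Si](c1ccccc1)(c1ccccc1)C(C)(C)C | intermediate
34 | but-2-yn-1-ol | CC#CCO | starting material
35 | (E)-2-(tributylstannyl)but-2-en-1-ol | C/C=C(/[Sn](CCCC)(CCCC)CCCC)CO | intermediate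
36 | (E)-2-iodobut-2-en-1-ol | C/C=C(/I)CO | intermediate
37 | (E)-tert-butyl[(2-iodobut-2-en-1-yl)oxy]dimethylsilane | C/C=C(/I)CO[Si](C)(C)C(C)(C)C | intermediate
38 | alkenyllithium from 37 (lithium in place of iodine) | C/C=C(/[Li])CO[Si](C)(C)C(C)(C)C | intermediate
39 | (E)-2-[(TBSO)methyl]but-2-enoic acid | C/C=C(/C(=O)O)CO[Si](C)(C)C(C)(C)C | intermediate
40 | mixed anhydride of 39 with 2,4,6-trichlorobenzoic acid | C/C=C(/C(=O)OC(=O)c1c(Cl)cc(Cl)cc1Cl)CO[Si](C)(C)C(C)(C)C | intermediate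
41 | 8α-{(E)-2-[(TBSO)methyl]but-2-enoyloxy}-15-(TBDPSO)-elema-1,3,11(13)-trien-12,6α-olide | C=C[C@]1(C)C[C@H](OC(=O)/C(=C/C)CO[Si](C)(C)C(C)(C)C)[C@H]2C(=C)C(=O)O[C@@H]2[C@H]1C(=C)CO[Si](c1ccccc1)(c1ccccc1)C(C)(C)C | intermediate
42 | CNP0111202.2, 8α-[(E)-2-(hydroxymethyl)but-2-enoyloxy]-15-hydroxyelema-1,3,11(13)-trien-12,6α-olide | C=C[C@]1(C)C[C@H](OC(=O)/C(=C/C)CO)[C@H]2C(=C)C(=O)O[C@@H]2[C@H]1C(=C)CO | target

**Step count**
Total: 27 steps. Longest linear sequence: 21 steps (steps 1–4, 8–22, 26, 27).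

**Steps most likely to fail, with fallbacks**

Step 21. The allylchromium may lose its E geometry by metallotropic shift before it adds, which would give the cis ring fusion; the α-branched aldehyde may enolise or epimerise at C5; lactonisation may stop at the hydroxy ester. The fallback replaces the chromium reagent by a configurationally stable allylboronate and sets out from alkyne 21. Its lithium acetylide is acylated with methyl chloroformate to give the methyl ynoate F1. Syn-hydroalumination with i-Bu2AlH/HMPA in THF and alkylation of the α-aluminio enoate with 2-(iodomethyl)-4,4,5,5-tetramethyl-1,3,2-dioxaborolane should give the 2-(methoxycarbonyl)allylboronate F2 with C8 cis to the ester. PPTS in MeOH removes the TES group to give the alcohol F3, and Dess–Martin oxidation gives the aldehyde F4. Warming F4 in toluene should bring about intramolecular allylboration through the same chair; acidic work-up lactonises the product to 32, where the route is rejoined.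

Step 9. Enolate geometry may not be controlled (wrong relative configuration at C5), facial selectivity on a substrate carrying several Lewis-basic ethers may be low or opposite, and the rearrangement to the quaternary centre may be slow enough for the ester to decompose. The fallback gives up reagent control and sets out from ester 14. LiN(i-Pr)2 and Me3SiCl/Et3N in THF at −78 °C give the silyl ketene acetal F5 (kinetic E(O) geometry), which on warming to rt rearranges through the chair to the trimethylsilyl ester F6. Hydrolysis gives 16 together with its (5S,10R) diastereomer F7; the two differ at C5 and C10 but share the fixed C8 centre, so they are separated by chromatography and 16 re-enters the route.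

Step 16. Tin may be delivered to the distal carbon or by cis addition, eroding regio- and geometric purity, and protodestannylation or iodination of the other alkenes may compete. The fallback builds the trisubstituted olefin by olefination and sets out from aldehyde 20. A Horner–Wadsworth–Emmons reaction with methyl bis(2,2,2-trifluoroethyl) bromophosphonoacetate (made by bromination of the commercial Still–Gennari phosphonate; t-BuOK, 18-crown-6, THF, −78 °C) should give the (E)-α-bromoenoate F8 with the ester cis to C8. Stille coupling of F8 with (tributylstannyl)methanol (Pd(PPh3)4, dioxane, 90 °C) replaces bromine by CH2OH with retention and gives 26, where the route is rejoined.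

**Further compounds**
F1 | step 21 | methyl ynoate from 21 (C11 carries CO2Me) | C=C[C@](C)(C[C@H](O[Si](C)(C)C(C)(C)C)C#CC(=O)OC)[C@@H](CO[Si](CC)(CC)CC)C(=C)CO[Si](c1ccccc1)(c1ccccc1)C(C)(C)C
F2 | step 21 | 2-(methoxycarbonyl)allyl pinacol boronate, O6 as TES ether (C8 trans to CH2B) | C=C[C@](C)(C[C@H](O[Si](C)(C)C(C)(C)C)/C=C(/CB1OC(C)(C)C(C)(C)O1)C(=O)OC)[C@@H](CO[Si](CC)(CC)CC)C(=C)CO[Si](c1ccccc1)(c1ccccc1)C(C)(C)C
F3 | step 21 | allylboronate with free C6 hydroxymethyl | C=C[C@](C)(C[C@H](O[Si](C)(C)C(C)(C)C)/C=C(/CB1OC(C)(C)C(C)(C)O1)C(=O)OC)[C@@H](CO)C(=C)CO[Si](c1ccccc1)(c1ccccc1)C(C)(C)C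
F4 | step 21 | allylboronate aldehyde | C=C[C@](C)(C[C@H](O[Si](C)(C)C(C)(C)C)/C=C(/CB1OC(C)(C)C(C)(C)O1)C(=O)OC)[C@@H](C=O)C(=C)CO[Si](c1ccccc1)(c1ccccc1)C(C)(C)C
F5 | step 9 | trimethylsilyl ketene acetal of 14 (C4 cis to the allylic oxygen) | C=C(CO[Si](c1ccccc1)(c1ccccc1)C(C)(C)C)/C=C(\OC/C=C(\C)C[C@H](O[Si](C)(C)C(C)(C)C)COCc1ccc(OC)cc1)O[Si](C)(C)C
F6 | step 9 | trimethylsilyl ester of 16 | C=C[C@](C)(C[C@H](O[Si](C)(C)C(C)(C)C)COCc1ccc(OC)cc1)[C@@H](C(=O)O[Si](C)(C)C)C(=C)CO[Si](c1ccccc1)(c1ccccc1)C(C)(C)C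
F7 | step 9 | (2S,3R,5S) diastereomer of acid 16 | C=C[C@@](C)(C[C@H](O[Si](C)(C)C(C)(C)C)COCc1ccc(OC)cc1)[C@H](C(=O)O)C(=C)CO[Si](c1ccccc1)(c1ccccc1)C(C)(C)C
F8 | step 16 | methyl (E)-2-bromoenoate from 20 (ester cis to C8) | C=C[C@](C)(C[C@H](O[Si](C)(C)C(C)(C)C)/C=C(/Br)C(=O)OC)[C@@H](CO[Si](CC)(CC)CC)C(=C)CO[Si](c1ccccc1)(c1ccccc1)C(C)(C)C
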